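The ten-membered carbocycle is opened at C2–C3, the allyl–vinyl single bond inside its skipped diene C10=C1–C2–C3=C4. In the precursor both carbons are electrophiles: C2 is the CH2 of a (Z)-allylic methyl carbonate, C3 the CH of a (Z)-alkenyl iodide. Both hang on the complete trans-disubstituted α-methylene-γ-butyrolactone that already bears the C5 epoxyangelate and the free C6 hydroxyl. A nickel-catalysed reductive cross-electrophile coupling with zinc unites these like-polarity carbons, closes the ring and gives the natural product directly; both Z olefins are carried in. The seco compound comes from an indium allylation of a bromomethyl δ-lactone that translactonises.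

Key step: step 16

Numbering used below: ring carbons C1–C10 as in a germacrane, C10(Me)=C1–C2H2–C3H=C4(Me)–C5(O-acyl)–C6(OH)–C7–C8(O)–C9H2; lactone carbons C11–C13.

Step 1
Reactants: 1 methyl angelate
Product: 2 (Z)-2-methylbut-2-en-1-ol
Conditions: DIBAL-H (iBu2AlH, 2.2 equiv), CH2Cl2, −78 to 0 °C; Rochelle salt work-up
Reagents that add atoms: none
Why: 1,2-hydride reduction of the conjugated ester (DIBAL-H ester reduction) should give the allylic alcohol without touching the (Z)-olefin, and no stereocentre is formed.

Step 2
Reactants: 2 (Z)-2-methylbut-2-en-1-ol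
Product: 3 (2S,3R)-epoxy alcohol
Conditions: Ti(OiPr)4 (10 mol %), L-(+)-diisopropyl tartrate (12 mol %), tBuOOH, 4 Å sieves, CH2Cl2, −20 °C
Reagents that add atoms: tert-butyl hydroperoxide CC(C)(C)OO
Why: Sharpless asymmetric epoxidation, in which the titanium–L-tartrate complex delivers oxygen to the olefin face that gives the (2S,3R)-epoxide, so both stereocentres are catalyst-set and the cis addition keeps the two methyl groups trans as in the (Z)-olefin.

Step 3
Reactants: 3 (2S,3R)-epoxy alcohol
Product: 4 (2R,3R)-epoxyangelic acid
Conditions: RuCl3 (2 mol %), NaIO4 (3 equiv), MeCN/EtOAc/H2O, 0 °C to rt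
Reagents that add atoms: sodium periodate [Na+].[O-]I(=O)(=O)=O; water O
Why: catalytic ruthenium tetroxide oxidation should take the primary alcohol through the aldehyde hydrate to the acid without opening the trisubstituted epoxide, so both stereocentres are retained (the C2 descriptor changes from S to R only because CO2H outranks C3).

Step 4
Reactants: 5 propargyl alcohol
Product: 7 (Z)-3-iodo-2-methylprop-2-en-1-ol, via alkenylmagnesium alkoxide 6 (not isolated)
Conditions: MeMgBr (2.5 equiv), CuI (10 mol %), THF, −10 °C to rt; then I2, −10 °C; aqueous work-up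
Reagents that add atoms: methylmagnesium bromide C[Mg]Br; iodine II
Why: copper-catalysed anti-carbomagnesiation of the magnesium alkoxide puts methyl on the internal carbon and magnesium on the terminal carbon cis to CH2O through a five-membered chelate, and iodinolysis with retention should fix the (Z)-alkenyl iodide.

Step 5
Reactants: 7 (Z)-3-iodo-2-methylprop-2-en-1-ol
Product: 8 (Z)-3-iodo-2-methylprop-2-enal
Conditions: MnO2 (15 equiv), CH2Cl2, rt, dark
Reagents that add atoms: none
Why: selective allylic oxidation with MnO2 under neutral conditions should give the enal and preserve the (Z)-iodoalkene.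

Step 6
Reactants: 5 propargyl alcohol
Product: 9 4-methoxybenzyl propargyl ether
Conditions: NaH, 4-methoxybenzyl chloride, Bu4NI (cat.), THF/DMF, 0 °C to rt
Reagents that add atoms: 4-methoxybenzyl chloride COc1ccc(CCl)cc1
Why: Williamson ether synthesis of a primary alkoxide with a benzylic chloride.

Step 7
Reactants: 9 4-methoxybenzyl propargyl ether
Product: 10 (4-methoxybenzyloxy)allene
Conditions: KOtBu (20 mol %), THF, 0 °C to rt
Reagents that add atoms: none
Why: base-catalysed propargyl-to-allenyl ether isomerisation, which stops at the alkoxyallene.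

Step 8
Reactants: 10 (4-methoxybenzyloxy)allene; 8 (Z)-3-iodo-2-methylprop-2-enal
Product: 12 anti-diol mono-PMB ether (3R,4S), via (E)-γ-alkoxyallylborane 11 (not isolated)
Conditions: (−)-Ipc2BH (from (+)-α-pinene), THF, −40 to 0 °C; then 8, −78 °C; NaOH, H2O2 work-up
Reagents that add atoms: none
Why: hydroboration of the terminal allene double bond and 1,3-boratropic equilibration give the (E)-γ-alkoxyallylborane, which adds through a closed chair transition state (reagent-controlled allylboration), the E geometry setting the anti C5/C6 relationship and the isopinocampheyl groups selecting the aldehyde face that gives (5R,6S).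

Step 9
Reactants: 12 anti-diol mono-PMB ether (3R,4S); 13 2-(bromomethyl)acrylic acid
Product: 14 bromomethylacrylate ester
Conditions: DIC, DMAP (10 mol %), CH2Cl2, 0 °C
Reagents that add atoms: none
Why: carbodiimide (Steglich-type) esterification of the only free hydroxyl (C5) at low temperature, leaving both stereocentres untouched.

Step 10
Reactants: 14 bromomethylacrylate ester
Product: 15 bromomethyl δ-lactone
Conditions: second-generation Hoveyda–Grubbs catalyst (H2IMes)Cl2Ru=CH(C6H4-2-OiPr) (5 mol %), toluene, 80 °C, 5 mM
Reagents that add atoms: none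
Why: ring-closing metathesis between the C7 vinyl group and the acrylate should close the six-membered unsaturated lactone with loss of ethene, the trisubstituted iodoalkene being inert and a phosphine-free catalyst sparing the allylic bromide.

Step 11
Reactants: 16 (Z)-3-methylpent-2-en-4-yn-1-ol
Product: 17 enynyl methyl carbonate
Conditions: ClCO2Me, pyridine, CH2Cl2, 0 °C
Reagents that add atoms: methyl chloroformate COC(=O)Cl
Why: acylation of the primary allylic alcohol with a chloroformate installs the later leaving group on C2 and keeps the Z geometry.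

Step 12
Reactants: 17 enynyl methyl carbonate
Product: 19 β,γ-unsaturated aldehyde carbonate, via dienylborane 18 (not isolated)
Conditions: Cy2BH (1.1 equiv), THF, 0 °C; then 30% H2O2, pH 8 phosphate buffer, 0 °C; used crude at once
Reagents that add atoms: hydrogen peroxide OO
Why: anti-Markovnikov monohydroboration of the terminal alkyne and buffered oxidation give a dienol that should protonate at the α-carbon to the β,γ-unsaturated aldehyde (alkyne hydroboration–oxidation) with the Z olefin unchanged.

Step 13
Reactants: 15 bromomethyl δ-lactone; 19 β,γ-unsaturated aldehyde carbonate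
Product: 21 γ-lactone C5 alcohol, via δ-lactone adduct 20 (not isolated)
Conditions: In powder (1.5 equiv), THF/H2O (3:1), 0 °C to rt; then CSA (10 mol %), CH2Cl2, rt
Reagents that add atoms: none
Why: indium-mediated Barbier-type allylation then acid-catalysed translactonisation, in which the allylindium reacts at its γ-carbon C7 through a closed chair transition state with the aldehyde approaching anti to the adjacent C6 ether (sets C7) and the ring-locked E-type allyl geometry giving the anti adduct (sets C8), after which the C8 hydroxyl attacks the δ-lactone carbonyl to give the more stable trans-γ-lactone and free the C5 hydroxyl.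

Step 14
Reactants: 21 γ-lactone C5 alcohol; 4 (2R,3R)-epoxyangelic acid
Product: 23 C5 epoxyangelate PMB ether, via mixed anhydride 22 (not isolated)
Conditions: 4, 2,4,6-trichlorobenzoyl chloride, Et3N, THF, 0 °C to rt; then 21, DMAP, toluene, rt to 40 °C
Reagents that add atoms: none
Why: Yamaguchi esterification, whose mixed anhydride and acyl-pyridinium intermediate should acylate the hindered allylic C5 hydroxyl (the only free one) with an α-quaternary acid that cannot epimerise.

Step 15
Reactants: 23 C5 epoxyangelate PMB ether
Product: 24 seco iodide carbonate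
Conditions: DDQ (1.5 equiv), CH2Cl2/pH 7 buffer (10:1), 0 °C
Reagents that add atoms: none
Why: oxidative cleavage of the 4-methoxybenzyl ether by DDQ under buffered conditions should free the C6 hydroxyl without acyl migration, epoxide opening or reaction at the olefins (no bis-allylic CH2 is present yet).

Step 16
Reactants: 24 seco iodide carbonate
Product: 25 CNP0108157.1 (target)
Conditions: NiBr2(dme) (30 mol %), 4,4′-di-tert-butyl-2,2′-bipyridine (36 mol %), Zn dust (4 equiv), DMA/THF (1:1), 40 °C, syringe-pump addition of 24 to 2 mM
Reagents that add atoms: none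
Why: Zinc reduces NiBr2(dme)/bipyridine to zerovalent nickel, which inserts into the C3–I bond with retention of the Z geometry; the alkenylnickel species then ionises the primary allylic carbonate (methyl carbonate leaves and collapses to CO2 and methoxide) and, after reduction by zinc, reductive elimination joins alkenyl carbon C3 to the unsubstituted allyl terminus C2. The closest known reaction type is the nickel-catalysed reductive cross-electrophile coupling of alkenyl halides with allylic acetates or carbonates, run here intramolecularly under high dilution. The only ring closed is the ten-membered carbocycle, by bond formation at the CH2 end of the allyl unit (endo with respect to the allyl system); closure at the tertiary end C10 would give an eight-membered ring with a quaternary centre and is disfavoured sterically. No stereocentre is created, and the four ring and two epoxide stereocentres are remote from the reacting carbons. The step needs Z,Z-selectivity and cross- over homo-coupling: the C3=C4 geometry is fixed in the alkenyl iodide, the C1=C10 geometry comes from the neryl-type carbonate and is reinforced by the lower strain of a cis olefin in a ten-membered ring, and slow addition at 2 mM should suppress dimers. The hindered secondary C5 ester, although allylic, should ionise far more slowly than the primary carbonate, and the free C6 hydroxyl, the epoxide and the α-methylene lactone are not expected to react under these conditions.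

Compound list

1 | methyl (2Z)-2-methylbut-2-enoate (methyl angelate) | C/C=C(/C)C(=O)OC | starting material
2 | (2Z)-2-methylbut-2-en-1-ol | C/C=C(/C)CO | intermediate
3 | [(2S,3R)-2,3-dimethyloxiran-2-yl]methanol ((2S,3R)-epoxy alcohol) | OC[C@]1(C)O[C@@H]1C | intermediate
4 | (2R,3R)-2,3-dimethyloxirane-2-carboxylic acid ((2R,3R)-epoxyangelic acid) | OC(=O)[C@]1(C)O[C@@H]1C | intermediate
5 | prop-2-yn-1-ol (propargyl alcohol) | C#CCO | starting material
6 | bromomagnesium (2Z)-3-(bromomagnesio)-2-methylprop-2-en-1-olate (alkenylmagnesium alkoxide) | Br[Mg]/C=C(/C)CO[Mg]Br | intermediate (not isolated)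
7 | (2Z)-3-iodo-2-methylprop-2-en-1-ol | I/C=C(/C)CO | intermediate
8 | (2Z)-3-iodo-2-methylprop-2-enal | I/C=C(/C)C=O | intermediate
9 | 1-methoxy-4-[(prop-2-yn-1-yloxy)methyl]benzene (4-methoxybenzyl propargyl ether) | C#CCOCc1ccc(OC)cc1 | intermediate
10 | 1-methoxy-4-[(propa-1,2-dien-1-yloxy)methyl]benzene ((4-methoxybenzyloxy)allene) | C=C=COCc1ccc(OC)cc1 | intermediate
11 | (E)-3-[(4-methoxybenzyl)oxy]allylbis(isopinocampheyl)borane, isopinocampheyl groups from (+)-α-pinene ((E)-γ-alkoxyallylborane) | COc1ccc(CO/C=C/CB([C@@H]2C[C@@H]3C[C@H]([C@H]2C)C3(C)C)[C@@H]2C[C@@H]3C[C@H]([C@H]2C)C3(C)C)cc1 | intermediate (not isolated)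
12 | (1Z,3R,4S)-1-iodo-4-[(4-methoxyphenyl)methoxy]-2-methylhexa-1,5-dien-3-ol (anti-diol mono-PMB ether) | I/C=C(/C)[C@@H](O)[C@@H](OCc1ccc(OC)cc1)C=C | intermediate
13 | 2-(bromomethyl)prop-2-enoic acid (2-(bromomethyl)acrylic acid) | C=C(CBr)C(=O)O | starting material
14 | (1Z,3R,4S)-1-iodo-4-[(4-methoxyphenyl)methoxy]-2-methylhexa-1,5-dien-3-yl 2-(bromomethyl)prop-2-enoate (bromomethylacrylate ester) | C=C(CBr)C(=O)O[C@H](/C(C)=C\I)[C@@H](OCc1ccc(OC)cc1)C=C | intermediate
15 | (5S,6R)-3-(bromomethyl)-6-[(1Z)-1-iodoprop-1-en-2-yl]-5-[(4-methoxyphenyl)methoxy]-5,6-dihydro-2H-pyran-2-one (bromomethyl δ-lactone) | BrCC1=C[C@H](OCc2ccc(OC)cc2)[C@@H](/C(C)=C\I)OC1=O | intermediate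
16 | (2Z)-3-methylpent-2-en-4-yn-1-ol | C#C/C(C)=C\CO | starting material
17 | methyl (2Z)-3-methylpent-2-en-4-yn-1-yl carbonate (enynyl methyl carbonate) | C#C/C(C)=C\COC(=O)OC | intermediate
18 | (2Z,4E)-5-(dicyclohexylboranyl)-3-methylpenta-2,4-dien-1-yl methyl carbonate (dienylborane) | COC(=O)OC/C=C(C)\C=C\B(C1CCCCC1)C1CCCCC1 | intermediate (not isolated)
19 | methyl (2Z)-3-methyl-5-oxopent-2-en-1-yl carbonate (β,γ-unsaturated aldehyde carbonate) | O=CC/C(C)=C\COC(=O)OC | intermediate
20 | (2Z,5R)-5-hydroxy-5-[(4S,5S,6R)-6-[(1Z)-1-iodoprop-1-en-2-yl]-5-[(4-methoxyphenyl)methoxy]-3-methylidene-2-oxooxan-4-yl]-3-methylpent-2-en-1-yl methyl carbonate (δ-lactone adduct) | C=C1C(=O)O[C@H](/C(C)=C\I)[C@@H](OCc2ccc(OC)cc2)[C@@H]1[C@H](O)C/C(C)=C\COC(=O)OC | intermediate (not isolated)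
21 | (2Z)-4-[(2R,3S)-3-[(1S,2R,3Z)-2-hydroxy-4-iodo-1-[(4-methoxyphenyl)methoxy]-3-methylbut-3-en-1-yl]-4-methylidene-5-oxooxolan-2-yl]-3-methylbut-2-en-1-yl methyl carbonate (γ-lactone C5 alcohol) | C=C1C(=O)O[C@H](C/C(C)=C\COC(=O)OC)[C@H]1[C@@H]([C@@H](/C(=C\I)C)O)OCc2ccc(OC)cc2 | intermediate
22 | (2R,3R)-2,3-dimethyloxirane-2-carboxylic 2,4,6-trichlorobenzoic anhydride (mixed anhydride) | Clc1cc(Cl)c(C(=O)OC(=O)[C@]2(C)O[C@@H]2C)c(Cl)c1 | intermediate (not isolated)
23 | (1S,2R,3Z)-4-iodo-1-[(2R,3S)-2-[(2Z)-4-[(methoxycarbonyl)oxy]-2-methylbut-2-en-1-yl]-4-methylidene-5-oxooxolan-3-yl]-1-[(4-methoxyphenyl)methoxy]-3-methylbut-3-en-2-yl (2R,3R)-2,3-dimethyloxirane-2-carboxylate (C5 epoxyangelate PMB ether) | C=C1C(=O)O[C@H](C/C(C)=C\COC(=O)OC)[C@H]1[C@@H]([C@@H](/C(=C\I)C)OC(=O)[C@]2(C)O[C@@H]2C)OCc3ccc(OC)cc3 | intermediate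
24 | (1S,2R,3Z)-1-hydroxy-4-iodo-1-[(2R,3R)-2-[(2Z)-4-[(methoxycarbonyl)oxy]-2-methylbut-2-en-1-yl]-4-methylidene-5-oxooxolan-3-yl]-3-methylbut-3-en-2-yl (2R,3R)-2,3-dimethyloxirane-2-carboxylate (seco iodide carbonate) | C=C1C(=O)O[C@H](C/C(C)=C\COC(=O)OC)[C@H]1[C@@H]([C@@H](/C(=C\I)C)OC(=O)[C@]2(C)O[C@@H]2C)O | intermediate
25 | (3aR,4S,5R,6Z,9Z,11aR)-4-hydroxy-6,10-dimethyl-3-methylidene-2-oxo-2,3,3a,4,5,8,11,11a-octahydrocyclodeca[b]furan-5-yl (2R,3R)-2,3-dimethyloxirane-2-carboxylate (CNP0108157.1) | C=C1C(=O)O[C@@H]2C/C(C)=C\C/C=C(/C)[C@@H](OC(=O)[C@]3(C)O[C@@H]3C)[C@@H](O)[C@@H]12 | target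

Total step count: 16. Longest linear sequence: 9 steps (steps 4, 5, 8, 9, 10, 13, 14, 15, 16).

Steps most likely to fail

1. Step 16. Intermolecular oligomerisation and hydrodehalogenation of the alkenyl iodide may outrun the slow ten-membered ring closure. The allylnickel intermediate may also lose its Z geometry or couple at C10. Fallback, setting out from 24 and returning at 25: a stannylative palladium cyclisation of Stille–Kelly type. Compound 24 is treated with hexamethylditin, Pd(PPh3)4 and LiCl in dioxane under high dilution. The iodide is exchanged to give the alkenyltrimethylstannane F1 (24 with SnMe3 in place of iodine). F1 then couples intramolecularly with the allylpalladium species formed from the carbonate (Stille allyl–alkenyl coupling; Pd2(dba)3/AsPh3 if F1 is isolated first) to give 25.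

2. Step 13. The allylindium may undergo reductive 1,4-elimination of the C6 ether, the β,γ-unsaturated aldehyde may isomerise into conjugation or lose its carbonate, or facial discrimination may be poor in the aqueous medium. Fallback, setting out from 14 and returning at 21: an allylboration route without low-valent metal. SN2′ borylation of 14 (B2pin2, CuCl cat., LiCl, KOAc, DMF) should give the borylmethylacrylate ester F4. Ring-closing metathesis with the second-generation Hoveyda–Grubbs catalyst then gives the lactone allylboronate F5. F5 adds to 19 in toluene through the same closed chair transition state, and CSA completes the translactonisation to 21.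

3. Step 8. Equilibration of the allylborane to the E isomer may be incomplete, which would erode the anti selectivity, and facial control with the small iodoenal may be imperfect. Fallback, setting out from 8 and returning at 12: syn-selective addition followed by inversion. (Z)-γ-Alkoxyallylboration of 8 (allyl 4-methoxybenzyl ether, sec-BuLi, (+)-Ipc2BOMe from (−)-α-pinene, BF3·OEt2, −78 °C) should give the syn alcohol F2. Mitsunobu reaction with 4-nitrobenzoic acid (PPh3, DIAD) inverts the carbinol to the 4-nitrobenzoate F3. Methanolysis (K2CO3, MeOH) then gives 12.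

Further compounds

F1 | step 16 | alkenyltrimethylstannane (24 with SnMe3 in place of iodine) | C=C1C(=O)O[C@H](C/C(C)=C\COC(=O)OC)[C@H]1[C@@H]([C@@H](/C(=C\[Sn](C)(C)C)C)OC(=O)[C@]2(C)O[C@@H]2C)O
F2 | step 8 | syn alcohol, (1Z,3S,4S)-1-iodo-4-[(4-methoxyphenyl)methoxy]-2-methylhexa-1,5-dien-3-ol | I/C=C(/C)[C@H](O)[C@@H](OCc1ccc(OC)cc1)C=C
F3 | step 8 | 4-nitrobenzoate, (1Z,3R,4S)-1-iodo-4-[(4-methoxyphenyl)methoxy]-2-methylhexa-1,5-dien-3-yl 4-nitrobenzoate | I/C=C(/C)[C@@H](OC(=O)c1ccc(cc1)[N+](=O)[O-])[C@@H](OCc1ccc(OC)cc1)C=C
F4 | step 13 | borylmethylacrylate ester (14 with pinacolboryl in place of bromine) | C=C(CB1OC(C)(C)C(C)(C)O1)C(=O)O[C@H](/C(C)=C\I)[C@@H](OCc1ccc(OC)cc1)C=C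
F5 | step 13 | lactone allylboronate (15 with pinacolboryl in place of bromine) | CC1(C)OB(CC2=C[C@H](OCc3ccc(OC)cc3)[C@@H](/C(C)=C\I)OC2=O)OC1(C)C
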